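The isoflavone is disconnected at C3–C1' and O1–C2. Its C2–C3–C4 chain with rings A and B is a chalcone whose ring B has moved from the carbon that becomes C2 to the one that becomes C3. The key step exploits this placement of ring B on C3 next to the C4 carbonyl, and the electron-rich 2,3,4-trimethoxyphenyl ring as migrating group. Oxidation of the 2'-hydroxychalcone 3 with Tl(NO3)3 in methanol shifts ring B to the α carbon, and acid then closes pyranone ring C in the same pot. The precursor, an (E)-2'-hydroxychalcone, comes from one aldol condensation of two commercial aromatics.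

Key step: step 2

Remark on the chemistry: the 2'-hydroxyl of the chalcone is carried unprotected. Its hydrogen bond to the carbonyl is relied on to keep it from competing with the alkene for the oxidant, and it is the nucleophile of the ring closure.

Step 1
Reactants: 1 2'-hydroxy-4',5'-dimethoxyacetophenone; 2 2,3,4-trimethoxybenzaldehyde
Product: 3 (E)-1-(2-hydroxy-4,5-dimethoxyphenyl)-3-(2,3,4-trimethoxyphenyl)prop-2-en-1-one
Conditions: KOH (50% aq., excess), EtOH, rt; then 2 M HCl, 0 °C
Reagents that add atoms: none
Why: Claisen–Schmidt (crossed aldol) condensation, in which the potassium enolate of the methyl ketone adds to the non-enolisable aldehyde and E1cB loss of hydroxide should give the conjugated enone as the thermodynamically preferred E isomer; no stereocentre is created.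

Step 2
Reactants: 3 (E)-1-(2-hydroxy-4,5-dimethoxyphenyl)-3-(2,3,4-trimethoxyphenyl)prop-2-en-1-one
Product: 5 6,7-dimethoxy-3-(2,3,4-trimethoxyphenyl)-4H-chromen-4-one, via rearranged dimethyl acetal 4 (not isolated)
Conditions: Tl(NO3)3·3H2O (1.1 equiv), MeOH, 0 °C to rt; filter off TlNO3; then 10% aq. HCl, reflux
Reagents that add atoms: methanol, CO (supplies the two acetal methoxy groups of 4 only; both leave again as methanol, so 5 holds no atom from a reagent)
Why: Trivalent thallium adds to the alkene of 3 with the metal on the α carbon and methanol on the benzylic β carbon; as the weak C–Tl bond ionises and monovalent thallium departs, ring B moves from Cβ to Cα through a phenonium ion, and the methoxy-stabilised cation left at Cβ takes up a second methanol to give acetal 4. On heating with HCl, 4 re-forms the oxocarbenium ion, the 2'-hydroxyl attacks it in a 6-exo-trig closure of pyranone ring C, and loss of methanol from the 2-methoxyisoflavanone gives the C2=C3 bond. The closest known reaction type is the oxidative rearrangement of 2'-hydroxychalcones to isoflavones with Tl(NO3)3 in methanol followed by acid cyclisation. No stereocentre remains, since the racemic α carbon of 4 becomes the sp2 carbon C3. The selectivity needed is aryl migration over attack of the phenol oxygen on the thallated chain (aurone or flavone) and over oxidation of ring A; the ortho and para methoxy groups of ring B stabilise the phenonium bridge, while the phenol is held in a hydrogen bond to the carbonyl and deactivated by it.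

Compound list
1 | 2'-hydroxy-4',5'-dimethoxyacetophenone, i.e. 1-(2-hydroxy-4,5-dimethoxyphenyl)ethan-1-one | CC(=O)c1cc(OC)c(OC)cc1O | starting material
2 | 2,3,4-trimethoxybenzaldehyde | COc1ccc(C=O)c(OC)c1OC | starting material
3 | (E)-1-(2-hydroxy-4,5-dimethoxyphenyl)-3-(2,3,4-trimethoxyphenyl)prop-2-en-1-one (trans 2'-hydroxychalcone) | COc1cc(O)c(cc1OC)C(=O)/C=C/c1ccc(OC)c(OC)c1OC | intermediate
4 | 1-(2-hydroxy-4,5-dimethoxyphenyl)-3,3-dimethoxy-2-(2,3,4-trimethoxyphenyl)propan-1-one (racemic at C2, not isolated) | COC(OC)C(c1ccc(OC)c(OC)c1OC)C(=O)c1cc(OC)c(OC)cc1O | intermediate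
5 | 6,7,2',3',4'-pentamethoxyisoflavone, i.e. 6,7-dimethoxy-3-(2,3,4-trimethoxyphenyl)-4H-chromen-4-one (no stereocentre) | COc1cc2occ(-c3ccc(OC)c(OC)c3OC)c(=O)c2cc1OC | target

Total step count: 2
Longest linear sequence: 2 steps (1 → 3 → 5)

Steps most likely to fail (the route has only two steps, so both are ranked and there is no third):

1. Step 2. The chelated phenol oxygen may trap the thallated intermediate before ring B has shifted, closing to an aurone or flavone. The oxidant may also attack electron-rich ring A, whose hydroxyl stands para to a methoxy group, instead of the alkene. Incomplete closure of the acetal in the acid stage would lower the outcome further. The fallback sets out from 1 and returns at 5, and it forms C3–C1' by cross-coupling instead of migration. Heating 1 with Me2NCH(OMe)2 (toluene, 90 °C) should give the enaminone (E)-3-(dimethylamino)-1-(2-hydroxy-4,5-dimethoxyphenyl)prop-2-en-1-one F1. I2 in CHCl3 at rt should iodinate its α carbon, and the phenol then closes ring C with loss of dimethylamine to give 3-iodo-6,7-dimethoxy-4H-chromen-4-one F2. Suzuki–Miyaura coupling of F2 with commercial 2,3,4-trimethoxyphenylboronic acid (COc1ccc(B(O)O)c(OC)c1OC) under Pd(PPh3)4, Na2CO3, DME/H2O, 85 °C (zerovalent palladium) should then deliver 5.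

2. Step 1. The condensation may stall, because the ketone reacts as its phenoxide and the aldehyde is ortho-substituted and deactivated by its para methoxy group. On long exposure to base the phenoxide may also add to the new enone, closing to the flavanone. The fallback sets out from 1 and returns at 3, with the phenol masked during the aldol step. MOMCl with NaH in DMF at 0 °C should give 1-[4,5-dimethoxy-2-(methoxymethoxy)phenyl]ethan-1-one F3. Condensation of F3 with 2 (KOH, EtOH, rt), now free of phenoxide, should give (E)-1-[4,5-dimethoxy-2-(methoxymethoxy)phenyl]-3-(2,3,4-trimethoxyphenyl)prop-2-en-1-one F4. Brief treatment of F4 with HCl in MeOH at 40 °C should remove the acetal and give 3.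

Further compounds
F1 | step 2 | (E)-3-(dimethylamino)-1-(2-hydroxy-4,5-dimethoxyphenyl)prop-2-en-1-one | CN(C)/C=C/C(=O)c1cc(OC)c(OC)cc1O
F2 | step 2 | 3-iodo-6,7-dimethoxy-4H-chromen-4-one | COc1cc2occ(I)c(=O)c2cc1OC
F3 | step 1 | 1-[4,5-dimethoxy-2-(methoxymethoxy)phenyl]ethan-1-one | CC(=O)c1cc(OC)c(OC)cc1OCOC
F4 | step 1 | (E)-1-[4,5-dimethoxy-2-(methoxymethoxy)phenyl]-3-(2,3,4-trimethoxyphenyl)prop-2-en-1-one | COCOc1cc(OC)c(OC)cc1C(=O)/C=C/c1ccc(OC)c(OC)c1OC
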